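## Structural features

The target is a trans-fused hydroazulene (daucane skeleton). A cycloheptene, numbered here C1 to C7, shares the C6–C7 bond with a cyclopentane made of C6, C7, C8, C9 and C10. C1 carries the (E)-2-methylbut-2-enoate (tiglate), C2=C3 is the ring alkene with a methyl group on C3, C4 is a methylene, C5 carries the 4-hydroxybenzoate, C6 a hydrogen, C7 an angular methyl group, and C10 a tertiary hydroxyl and an isopropyl group. Four stereocentres stand in a row (C1, C7, C6, C5) and the fifth, C10, is bonded to C6. The configuration is 1R,5S,6S,7S,10S: H-6, the C10 hydroxyl and both ester oxygens lie on one face (called α below), the C7 methyl and the isopropyl group on the other (β), and the oxygens on C5 and C10 are 1,3-syn. Fragile points are the allylic ester at C1, the reducible tiglate, the free phenol (to be masked during both acylations), the C6 hydrogen once C5 is a ketone (epimerisation to the cis-fused isomer) and the C10 oxygen β to that ketone (elimination, retro-aldol). The real difficulty is the congested C7–C6–C10 region: a quaternary C7 between two oxygenated carbons, a trans ring fusion in which C5 stands cis to both the methyl and the isopropyl group, and a C5 hydrogen that has to be placed on the hindered β face. The key step uses the fact that C2=C3(CH3) is a propyne unit and that C4–C5–C6(–C7)–C1 can be drawn as a 1-siloxyvinylcyclopropane whose three-membered ring (C1, C6, C7) is fused to the five-membered ring. A rhodium-catalysed (5+2) cycloaddition then closes the seven-membered ring and leaves C5 as an enol ether.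

## Logic of the disconnections

29 to 28: the aryl O–acyl bond of a hindered aryl ester is cut last. The phenol must be masked while both alcohol acylations are done, and the mask must survive acidic fluoride and acyl-transfer catalysis. The demand on the forward step is cleavage of an aryl ester beside two alkyl esters.

28 to 26 + 27: the C1–O acyl bond is cut. The allylic tiglate is the most reduction- and ionisation-sensitive group and is therefore formed after all reductions and desilylations. The forward step must acylate a neopentyl secondary hydroxyl while the tertiary C10 hydroxyl stays untouched.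

26 to 25: the two alkyl O–Si bonds (C1, C10) are cut together. One acidic fluoride treatment is required that leaves two esters intact.

25 to 21 + 23 (through 24), and 23 to 22: the C5–O acyl bond is cut. In 21 the C5 hydroxyl is the only free hydroxyl, so no selectivity between C1 and C5 is needed. The demand is an activation strong enough for a hindered equatorial alcohol.

21 to 20: the C5–H bond is cut. The hydrogen must arrive on the β face, which is shielded by the C7 methyl and the isopropyl group. A hydride, whether external or delivered from the C10 oxygen, would come from the α face and give the 1,3-anti diol. The forward step must therefore be an electron-transfer reduction under thermodynamic control.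

20 to 19: the C6–H bond is cut and the ketone is returned to its silyl enol ether. This removes two stereocentres (C5, C6) and exposes the cycloadduct. The forward step must protonate C6 on the α face under kinetic conditions.

19 to 17 + 18: C3–C4 and C1–C2 are cut (key step). The seven-membered ring disappears and the problem becomes a bicyclo[3.1.0]hexane plus a three-carbon gas. The demands are cleavage of C1–C6 and not C6–C7, the correct orientation of 18, and retention at C1.

17 to 16 to 15 to 14: the enol O–Si bond, the C5 carbonyl and the side-chain protecting group are taken back in turn. The acetyl group may appear only after all organolithium chemistry and after the cyclopropanol is silylated, because a free 2-acylcyclopropanol would open.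

14 to 13 to 10 (through 11 and 12): the O–Si bond and then the C1–O bond are traced back to a C1–Br bond of a gem-dibromide. The forward sequence must exchange the exo bromine and then move boron to the endo position by an invertive 1,2-shift.

10 to 8 + 9: C1–C6 and C1–C7 are cut (carbene addition). This leaves a monocyclic cyclopentene. The carbene must add to the face of the C10 oxygen.

8 to 7 to 5 + 6: the acetal O–C bond and the C4–C5 bond are cut, leaving an enal and a methyl nucleophile. The side-chain oxygen has to be protected without forming an alkoxide, since an alkoxide 1,3 to the tertiary silyl ether would invite silyl migration.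

5 to 2 (through 3 and 4) to 1: the C6=C7 bond is cut (aldol condensation) and C5 is reconnected to C7 as the ring alkene of a cyclohexene (ozonolysis retron). C10 then comes from the chiral pool with its oxygen and isopropyl group in place.

## Other disconnections considered

Alternative 1: The cut is made at C7–C6 and C7–C1, so that C7 becomes the carbene carbon of an α-diazo ketone A1 whose C10 carries a 2,6-dimethoxy-4-methylphenyl ring; the arene supplies C1 to C6. In the forward sense Rh2(O2CCF3)4 (divalent rhodium) would generate the carbene, which would cyclopropanate the ipso–ortho bond of the arene. A 6π ring opening would then give the cycloheptatriene A2 with both rings formed.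
- In its favour: one step forms two rings, two C–C bonds and the quaternary C7, and the arene already carries the C3 methyl group and oxygen at C1 and C5.
- Because the aryl ring is symmetrical there is no regiochemical question in the ring-forming step. On this point, and on the number of steps to the bicyclic skeleton, the alternative is the better plan.
- Against it: the carbene must attack an ipso–ortho bond whose ortho carbon bears a methoxy group, where electron-rich arenes tend to divert metal carbenes into aromatic substitution or ylide formation. The tertiary benzylic silyl ether is a further ylide-forming site.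
- The configuration of C7 relative to C10 would be decided by which face of a rotating aryl ring is attacked, whereas the chosen route relays it through a rigid cyclopentene.
- C10 would need an enantioselective carbonyl addition, while the chosen route takes it from the chiral pool.
- After the key step A2 is at the wrong oxidation level. Two enol ethers must be told apart, C1 and C5 reduced with control, the unsaturation moved to C2=C3 and the C8 ketone deleted. These corrections include the same C6 protonation and C5 reduction as the chosen plan and add several more.
- Comparison: both plans rest on rhodium catalysis of comparable precedent. The (5+2) product already has C2=C3, the C1 oxygen with its configuration and no oxygen at C8, so the overall count should favour the chosen plan despite its longer approach to the key step.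

Alternative 2: C1–C7 is cut together with a temporary bond C2–C6. This opens the seven-membered ring to an acylcyclopentene A3: an enone C5(=O)–C6=C7 that carries, through C4 and a tertiary carbinol C3, an (E)-silyl enol ether C2=C1. Irradiation near 350 nm would give, by intramolecular (2+2) photocycloaddition, the cyclobutane A4 (bonds C1–C7 and C2–C6). A reductive fragmentation of C2–C6 from the C5 ketyl, with loss of the C3 hydroxyl, would then converge on 20.
- In its favour: the tether length fixes the regiochemistry of the photocycloaddition, the quaternary C7 is formed without a metal, and the C1 configuration follows from the enol ether geometry.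
- The position of the C2=C3 double bond is fixed by where the hydroxyl leaves. On this point the alternative is the better plan, since no orientation of an unsymmetrical two-carbon partner has to be controlled.
- The cyclopentene would come from the same chiral-pool aldehyde 5, so the two plans are equal in the origin of C10.
- Against it: facial selectivity with respect to C10 again rests on isopropyl against siloxy.
- The fragmentation must break C2–C6 and not C6–C7, although the latter would give the more stable tertiary radical.
- A3 is a β-hydroxy ketone open to retro-aldol cleavage and to Norrish-type side reactions. It also needs an aldol addition to a ketone, whose uncontrolled C3 centre multiplies isomers.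
- Comparison: since the sequence ends at the same ketone, the same protonation and reduction remain. The step count would be comparable, with more steps of low precedent.

Alternative 3: The bicycle is cut at C6–C7 and at the C10–O bond to a ten-membered ring, the epoxy cyclodecadiene A5. It has a C1–C7 epoxide, a C2=C3 alkene with cis ring bonds and a C6=C10 alkene with trans ring bonds (Z by the sequence rule, since isopropyl outranks C9). BF3·OEt2 would open the epoxide at the tertiary C7, C6 of the facing alkene would attack C7 with inversion, and water would capture the C10 cation anti to the new bond. This would give the diol A6.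
- In its favour: one step would set C1, C7, C6 and C10 from the ring conformation, give the trans fusion directly and leave the C1 and C10 hydroxyls free beside a protected C5 oxygen.
- The end game from A6 would be about four steps. On the C6 and C5 configurations, which the chosen route must set by a kinetic protonation and a thermodynamic reduction, the alternative is the better plan.
- Against it: A5 is a vinyl epoxide, so a Lewis acid can ionise the allylic C1–O bond as readily as the tertiary C7–O bond, and a semipinacol-type hydride shift competes.
- The tertiary cation at C10 is more likely to lose a proton than to wait for water.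
- A ten-membered ring with one cis and one trans trisubstituted alkene, a defined epoxide and a C5 stereocentre would have to be made as a single enantiomer by macrocyclisation, for which no short route is evident.
- Comparison: the alternative moves all the risk to the front. Its key step is a cation cascade steered only by conformation, whereas the (5+2) cycloaddition is metal-templated with a defined order of bond formation. The total number of steps would very probably be higher.

Key step: step 11

Remark 1: (R)-(−)-terpinen-4-ol (1) is assumed to be available in high enantiomeric purity; C10 is the only source of absolute configuration, so enriched material would have to be upgraded first.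
Remark 2: the carbinol carbon C5 formed in step 3 is carried as both epimers through 7, 8 and 10 to 15 and is removed in step 9; it is written without a descriptor in those structures.

## Route

Step 1
Reactants: 1 (R)-terpinen-4-ol
Product: 2 (R)-triethyl{[4-methyl-1-(propan-2-yl)cyclohex-3-en-1-yl]oxy}silane
Conditions: Et3SiOTf, 2,6-lutidine, CH2Cl2, 0 °C
Reagents that add atoms: triethylsilyl trifluoromethanesulfonate, CC[Si](CC)(CC)OS(=O)(=O)C(F)(F)F
Why: Silylation of a hindered tertiary alcohol with a silyl triflate and a hindered pyridine base; the ether removes the acidic proton and most of the donor ability of the future C10 oxygen for steps 3 to 11, and no stereocentre is touched.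

Step 2
Reactants: 2 (R)-triethyl{[4-methyl-1-(propan-2-yl)cyclohex-3-en-1-yl]oxy}silane
Product: 5 (S)-2-methyl-5-(propan-2-yl)-5-(triethylsilyloxy)cyclopent-1-ene-1-carbaldehyde, via ozonide 3 (not isolated), via keto aldehyde 4 (not isolated)
Conditions: O3, CH2Cl2, −78 °C; Me2S, −78 °C to rt; then piperidine (cat.), AcOH (cat.), toluene, rt to 50 °C
Reagents that add atoms: ozone, [O-][O+]=O
Why: Ozonolysis of the trisubstituted ring alkene and reductive work-up give the 1,6-keto aldehyde; piperidinium acetate converts the aldehyde into its enamine, which adds to the methyl ketone and dehydrates (intramolecular aldol condensation) to the cyclopentene carbaldehyde. The C10 centre comes unchanged from 1 (its descriptor changes from R to S only because the ranking of its neighbours changes).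

Step 3
Reactants: 5 (S)-2-methyl-5-(propan-2-yl)-5-(triethylsilyloxy)cyclopent-1-ene-1-carbaldehyde; 6 methylmagnesium bromide
Product: 7 1-[(5S)-2-methyl-5-(propan-2-yl)-5-(triethylsilyloxy)cyclopent-1-en-1-yl]ethan-1-ol (both epimers at the carbinol carbon C5)
Conditions: MeMgBr, THF, −78 to 0 °C; then aq NH4Cl
Reagents that add atoms: methylmagnesium bromide (6), C[Mg]Br
Why: Grignard 1,2-addition to a β,β-disubstituted enal, whose fully substituted β-carbon blocks conjugate addition; the new carbinol centre is not controlled and is erased in step 9. The cold quench avoids silyl migration from the C10 oxygen to the new alkoxide.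

Step 4
Reactants: 7 1-[(5S)-2-methyl-5-(propan-2-yl)-5-(triethylsilyloxy)cyclopent-1-en-1-yl]ethan-1-ol
Product: 8 benzyloxymethyl ether of 7
Conditions: BnOCH2Cl, i-Pr2NEt, Bu4NI (cat.), CH2Cl2, 0 °C to rt
Reagents that add atoms: benzyl chloromethyl ether, ClCOCc1ccccc1
Why: Alkylation of the secondary alcohol with a reactive chloromethyl ether under amine-base conditions, so that no alkoxide is formed next to the tertiary silyl ether. The acetal is stable to base and organolithiums, is a good lithium-coordinating site beside the future cyclopropane and is removed by hydrogenolysis once no alkene remains.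

Step 5
Reactants: 8 benzyloxymethyl ether of 7; 9 bromoform
Product: 10 gem-dibromocyclopropane: CBr2 (C1) bridging C6 and C7 of 8 on the α face (the face of the C10 siloxy group), giving a 6,6-dibromobicyclo[3.1.0]hexane with the C7 methyl and the C6 side chain on the β side
Conditions: CHBr3, KOtBu, pentane, −20 to 0 °C
Reagents that add atoms: bromoform (9), BrC(Br)Br
Why: α-Elimination of HBr from bromoform gives dibromocarbene, which adds stereospecifically to the electron-rich tetrasubstituted alkene (cheletropic cyclopropanation). Addition should occur on the face of the C10 siloxy group, because the isopropyl group bound directly to C10 shields the other face more than the oxygen-linked silyl group; this sets C6 and C7. The adduct is kept cold and used at once, since 6,6-dibromobicyclo[3.1.0]hexanes open thermally to bromocyclohexenes.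

Step 6
Reactants: 10 gem-dibromocyclopropane
Product: 13 endo-cyclopropanol (C1–OH cis to C8 and C10 and trans to the C7 methyl and the C6 side chain), via carbenoid 11 (not isolated), via boronate 12 (not isolated)
Conditions: n-BuLi, THF/Et2O/pentane, −100 °C; catecholborane, −100 °C to rt; then NaOH, H2O2, THF/H2O, 0 °C
Reagents that add atoms: hydrogen peroxide, OO; catecholborane, B1Oc2ccccc2O1; n-butyllithium, [Li]CCCC
Why: Bromine–lithium exchange should take the exo bromine, the one cis to the side chain, because the acetal oxygen can hold lithium in a five-membered chelate while the silyl ether on C10 is a poor donor. The carbenoid adds to the borane and hydride shifts from boron to C1 with loss of the endo bromide and inversion (1,2-metallate rearrangement, the known conversion of 1,1-dibromocyclopropanes into cyclopropanols), which places boron endo. Oxidation of the C–B bond with retention gives the endo cyclopropanol.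

Step 7
Reactants: 13 endo-cyclopropanol
Product: 14 tert-butyldimethylsilyl ether of 13
Conditions: t-BuMe2SiOTf, 2,6-lutidine, CH2Cl2, −78 to 0 °C
Reagents that add atoms: tert-butyldimethylsilyl trifluoromethanesulfonate, CC(C)(C)[Si](C)(C)OS(=O)(=O)C(F)(F)F
Why: Silylation of a hindered hydroxyl with a silyl triflate at low temperature; the robust silyl ether prevents the ring opening that a free cyclopropanol would undergo once the neighbouring acetyl group is present.

Step 8
Reactants: 14 tert-butyldimethylsilyl ether of 13
Product: 15 1-(bicyclo[3.1.0]hexan-1-yl)ethanol: side chain CH(OH)CH3 on C6, other groups as in 14 (both epimers at C5)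
Conditions: H2 (1 atm), Pd(OH)2/C, EtOAc, rt
Reagents that add atoms: none
Why: Hydrogenolysis of the benzylic C–O bond and collapse of the resulting hemiacetal; silyl ethers and the cyclopropane are not affected in a neutral aprotic solvent and no alkene is present.

Step 9
Reactants: 15 secondary alcohol
Product: 16 methyl ketone: acetyl group on C6, endo OSiMe2t-Bu on C1, methyl on C7, OSiEt3 and isopropyl on C10
Conditions: (n-Pr4N)[RuO4] (cat.), N-methylmorpholine N-oxide, MS 4 Å, CH2Cl2, rt
Reagents that add atoms: none
Why: Ley–Griffith oxidation of the secondary alcohol under neutral conditions gives the ketone and removes the uncontrolled carbinol centre; the 2-siloxycyclopropyl ketone is stable as long as the silyl ether is intact and no acid is present.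

Step 10
Reactants: 16 methyl ketone
Product: 17 (1S,6R,7S,10S)-siloxyvinylcyclopropane: bicyclo[3.1.0]hexane with 1-(trimethylsilyloxy)vinyl on C6, endo OSiMe2t-Bu on C1, methyl on C7, OSiEt3 and isopropyl on C10
Conditions: LiN(i-Pr)2, Me3SiCl, THF, −78 °C
Reagents that add atoms: chlorotrimethylsilane, C[Si](C)(C)Cl
Why: The only α-hydrogens are those of the methyl group, so deprotonation in the presence of the silyl chloride gives the 1-siloxyvinyl group regiospecifically. A lithium amide is preferred to a silyl triflate because a Lewis acid could open the donor–acceptor cyclopropane.

Step 11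
Reactants: 17 siloxyvinylcyclopropane; 18 propyne
Product: 19 (1R,7S,10S)-cyclohepta-2,5-diene fused at C6–C7 to the cyclopentane: 1α-OSiMe2t-Bu, C2=C3 with methyl on C3, trimethylsilyl enol ether C5=C6, methyl on C7, OSiEt3 and isopropyl on C10
Conditions: [Rh(CO)2Cl]2 (5 mol %), propyne (excess), ClCH2CH2Cl, sealed tube, 60 to 80 °C
Reagents that add atoms: propyne (18), CC#C
Why: A Rh(CO)Cl fragment (monovalent rhodium) binds the siloxyvinyl group and adds oxidatively into C1–C6, the cyclopropane bond flanked by the siloxy donor on C1 and the vinyl group on C6, to give a σ-alkyl/π-allyl rhodacyclohexene (trivalent rhodium); insertion into C6–C7 would need a tertiary alkyl–rhodium bond at the quaternary C7 and is not expected. Propyne then inserts into the bond from rhodium to the allyl terminus C4 (new bond C3–C4), and C(sp2)–C(sp3) reductive elimination joins C2 to C1. The closest known reaction type is the rhodium-catalysed intermolecular (5+2) cycloaddition of 1-siloxyvinylcyclopropanes with alkynes. The seven-membered ring is closed by that reductive elimination from an eight-membered rhodacycle, that is by ring expansion of the metallacycle and not by a pericyclic closure. No stereocentre is created: C6 becomes trigonal, C7 and C10 are untouched, and C1 passes from C6 to rhodium to C2 with retention, so the endo siloxy group of 17 becomes the 1α oxygen, trans to the C7 methyl. Two selectivities are needed: cleavage of C1–C6, secured by the quaternary C7 and by donor activation, and the orientation of propyne with its CH terminus next to C1. The orientation rests on the crowding around C1 (siloxy group, quaternary C7), which should disfavour a methyl-bearing carbon on rhodium beside it; it runs against the weak opposite preference of unhindered vinylcyclopropanes and is the less secure of the two. C1 has no β-hydrogen, so β-hydride elimination is not available, and the enol ether left at C5 is the masked ketone needed next.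

Step 12
Reactants: 19 cycloheptadiene silyl enol ether
Product: 20 (1R,6R,7S,10S)-trans-fused ketone: C5=O, H-6 α, 1α-OSiMe2t-Bu, C2=C3, 10α-OSiEt3
Conditions: Bu4NF, AcOH, THF, −78 °C
Reagents that add atoms: none
Why: Fluoride cleaves the enol O–SiMe3 bond far faster than the tertiary triethylsilyl and the hindered tert-butyldimethylsilyl ethers, and the enolate is protonated at once by acetic acid (kinetic protonation). The proton should enter C6 on the α face, away from the C7 methyl and the C10 isopropyl group that sit directly on the two flanking carbons, which gives the trans ring fusion. Basic or prolonged acidic conditions are avoided so that C6 cannot equilibrate.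

Step 13
Reactants: 20 trans-fused ketone
Product: 21 (1R,5S,6S,7S,10S)-alcohol: 5α-OH (equatorial, cis to H-6, syn to the C10 oxygen), other groups as in 20
Conditions: Li, NH3(l)/THF, t-BuOH, −78 °C; then NH4Cl
Reagents that add atoms: none
Why: Dissolving-metal reduction of the ketone gives the thermodynamically preferred equatorial 5α-alcohol (H-5 axial and anti to H-6). A hydride reagent, external or delivered from the C10 oxygen, would attack the open α face and give the 5β epimer. Electron transfer should be faster than removal of the hindered C6 hydrogen, and the isolated alkene and the silyl ethers should not be reduced at −78 °C.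

Step 14
Reactants: 22 4-hydroxybenzoic acid
Product: 23 4-(2,2-dimethylpropanoyloxy)benzoic acid
Conditions: t-BuCOCl, NaOH, H2O, 0 °C; then HCl
Reagents that add atoms: pivaloyl chloride, CC(C)(C)C(Cl)=O
Why: Schotten–Baumann acylation: the phenoxide is acylated in aqueous base and any mixed anhydride formed at the carboxylate is hydrolysed. The hindered aryl pivalate masks the phenol through steps 15 to 17 without acting as an acyl donor itself.

Step 15
Reactants: 21 alcohol; 23 4-(2,2-dimethylpropanoyloxy)benzoic acid
Product: 25 C5 ester: 5α-O-[4-(pivaloyloxy)benzoyl] derivative of 21, via mixed anhydride 24 (not isolated)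
Conditions: 2,4,6-Cl3C6H2COCl, Et3N, THF, rt; then 21, DMAP, toluene, rt to 50 °C
Reagents that add atoms: 4-(2,2-dimethylpropanoyloxy)benzoic acid (23), CC(C)(C)C(=O)Oc1ccc(cc1)C(O)=O; 2,4,6-trichlorobenzoyl chloride (its atoms stay only in 24), ClC(=O)c1c(Cl)cc(Cl)cc1Cl
Why: Yamaguchi esterification: DMAP attacks the unhindered carbonyl of the mixed anhydride and transfers the aroyl group to the only free hydroxyl, the equatorial C5–OH; no stereocentre is affected.

Step 16
Reactants: 25 C5 ester
Product: 26 diol: C1–OH and C10–OH free, 5α-O-[4-(pivaloyloxy)benzoyl]
Conditions: HF·pyridine, pyridine, THF, 0 °C to rt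
Reagents that add atoms: none
Why: Acidic fluoride cleaves both alkyl silyl ethers, while the benzoate and the aryl pivalate, which would be at risk with basic fluoride, are stable to HF·pyridine.

Step 17
Reactants: 26 diol; 27 (E)-2-methylbut-2-enoyl chloride (tigloyl chloride)
Product: 28 1α-O-tigloyl 5α-O-[4-(pivaloyloxy)benzoyl] diester with free C10–OH
Conditions: tigloyl chloride, DMAP, pyridine, CH2Cl2, 40 °C
Reagents that add atoms: (E)-2-methylbut-2-enoyl chloride (27), C/C=C(\C)C(Cl)=O
Why: DMAP-catalysed acylation of the neopentyl allylic C1–OH with the acid chloride. The tertiary C10–OH does not react under these conditions, the aryl pivalate is too hindered to pass on its acyl group, and the tiglate is the stable alkene isomer, so the (E) geometry is kept.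

Step 18
Reactants: 28 diester pivalate
Product: 29 target, (1R,5S,6S,7S,10S)-1-O-tigloyl-5-O-(4-hydroxybenzoyl) diester with free C10–OH
Conditions: pyrrolidine, CH2Cl2, 0 °C to rt
Reagents that add atoms: none
Why: Aminolysis of the aryl ester: the phenoxide is a far better leaving group than the two secondary alkoxides, so the pivaloyl group is removed selectively and the hindered benzoate and tiglate esters stay intact.

## Compound list

1 | (R)-terpinen-4-ol, (R)-4-methyl-1-(propan-2-yl)cyclohex-3-en-1-ol | CC1=CC[C@@](O)(C(C)C)CC1 | starting material
2 | (R)-triethyl{[4-methyl-1-(propan-2-yl)cyclohex-3-en-1-yl]oxy}silane | CC1=CC[C@@](O[Si](CC)(CC)CC)(C(C)C)CC1 | intermediate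
3 | secondary ozonide of 2 (1,2,4-trioxolane across the former C=C; acetal carbons unassigned) | CC12CC[C@](O[Si](CC)(CC)CC)(C(C)C)CC(OO1)O2 | intermediate (not isolated)
4 | (R)-6-oxo-3-(propan-2-yl)-3-(triethylsilyloxy)heptanal | O=CC[C@@](O[Si](CC)(CC)CC)(C(C)C)CCC(C)=O | intermediate (not isolated)
5 | (S)-2-methyl-5-(propan-2-yl)-5-(triethylsilyloxy)cyclopent-1-ene-1-carbaldehyde (CHO = C5; ring = C6, C7, C8, C9, C10) | O=CC1=C(C)CC[C@]1(O[Si](CC)(CC)CC)C(C)C | intermediate
6 | methylmagnesium bromide | C[Mg]Br | starting material
7 | 1-[(5S)-2-methyl-5-(propan-2-yl)-5-(triethylsilyloxy)cyclopent-1-en-1-yl]ethan-1-ol, both epimers at the carbinol carbon | CC(O)C1=C(C)CC[C@]1(O[Si](CC)(CC)CC)C(C)C | intermediate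
8 | benzyloxymethyl ether of 7 | CC(OCOCc1ccccc1)C1=C(C)CC[C@]1(O[Si](CC)(CC)CC)C(C)C | intermediate
9 | bromoform | BrC(Br)Br | starting material
10 | 6,6-dibromobicyclo[3.1.0]hexane from 8: CBr2 (C1) on the α face, bridging C6 and C7; 10S | CC(OCOCc1ccccc1)[C@]12C(Br)(Br)[C@@]1(C)CC[C@]2(O[Si](CC)(CC)CC)C(C)C | intermediate
11 | exo-lithio endo-bromo carbenoid from 10 (Li cis to the C6 side chain and the C7 methyl) | CC(OCOCc1ccccc1)[C@]12[C@@]([Li])(Br)[C@@]1(C)CC[C@]2(O[Si](CC)(CC)CC)C(C)C | intermediate (not isolated)
12 | endo cyclopropyl catechol boronate (1,3,2-benzodioxaborol-2-yl on C1, cis to C8 and C10) | CC(OCOCc1ccccc1)[C@]12[C@@H](B3Oc4ccccc4O3)[C@@]1(C)CC[C@]2(O[Si](CC)(CC)CC)C(C)C | intermediate (not isolated)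
13 | endo cyclopropanol (C1–OH cis to C8 and C10, H-1 exo) | CC(OCOCc1ccccc1)[C@]12[C@@H](O)[C@@]1(C)CC[C@]2(O[Si](CC)(CC)CC)C(C)C | intermediate
14 | tert-butyldimethylsilyl ether of 13 | CC(OCOCc1ccccc1)[C@]12[C@@H](O[Si](C)(C)C(C)(C)C)[C@@]1(C)CC[C@]2(O[Si](CC)(CC)CC)C(C)C | intermediate
15 | secondary alcohol: CH(OH)CH3 on C6, ring configured as in 17, both epimers at C5 | CC(O)[C@]12[C@@H](O[Si](C)(C)C(C)(C)C)[C@@]1(C)CC[C@]2(O[Si](CC)(CC)CC)C(C)C | intermediate
16 | methyl ketone: acetyl on C6, ring configured as in 17 | CC(=O)[C@]12[C@@H](O[Si](C)(C)C(C)(C)C)[C@@]1(C)CC[C@]2(O[Si](CC)(CC)CC)C(C)C | intermediate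
17 | (1S,6R,7S,10S)-siloxyvinylcyclopropane (bicyclo[3.1.0]hexane: cyclopropane C1, C6, C7; 1-(trimethylsilyloxy)vinyl on C6; endo OSiMe2t-Bu on C1; methyl on C7; OSiEt3 and isopropyl on C10) | C=C(O[Si](C)(C)C)[C@]12[C@@H](O[Si](C)(C)C(C)(C)C)[C@@]1(C)CC[C@]2(O[Si](CC)(CC)CC)C(C)C | intermediate
18 | propyne | CC#C | starting material
19 | (1R,7S,10S)-bicyclic cyclohepta-2,5-diene with trimethylsilyl enol ether at C5=C6 | CC(C)(C)[Si](C)(C)O[C@@H]1C=C(C)CC(O[Si](C)(C)C)=C2[C@]1(C)CC[C@]2(O[Si](CC)(CC)CC)C(C)C | intermediate
20 | (1R,6R,7S,10S)-trans-fused C5 ketone | CC(C)(C)[Si](C)(C)O[C@@H]1C=C(C)CC(=O)[C@@H]2[C@]1(C)CC[C@]2(O[Si](CC)(CC)CC)C(C)C | intermediate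
21 | (1R,5S,6S,7S,10S)-5α-alcohol | CC(C)(C)[Si](C)(C)O[C@@H]1C=C(C)C[C@H](O)[C@@H]2[C@]1(C)CC[C@]2(O[Si](CC)(CC)CC)C(C)C | intermediate
22 | 4-hydroxybenzoic acid | OC(=O)c1ccc(O)cc1 | starting material
23 | 4-(2,2-dimethylpropanoyloxy)benzoic acid | CC(C)(C)C(=O)Oc1ccc(cc1)C(O)=O | intermediate
24 | mixed anhydride of 23 with 2,4,6-trichlorobenzoic acid | CC(C)(C)C(=O)Oc1ccc(cc1)C(=O)OC(=O)c1c(Cl)cc(Cl)cc1Cl | intermediate (not isolated)
25 | (1R,5S,6S,7S,10S)-C5 ester: 5-O-[4-(pivaloyloxy)benzoyl], 1-OSiMe2t-Bu, 10-OSiEt3 | CC(C)(C)[Si](C)(C)O[C@@H]1C=C(C)C[C@H](OC(=O)c3ccc(OC(=O)C(C)(C)C)cc3)[C@@H]2[C@]1(C)CC[C@]2(O[Si](CC)(CC)CC)C(C)C | intermediate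
26 | (1R,5S,6S,7S,10S)-1,10-diol 5-[4-(pivaloyloxy)benzoate] | O[C@@H]1C=C(C)C[C@H](OC(=O)c3ccc(OC(=O)C(C)(C)C)cc3)[C@@H]2[C@]1(C)CC[C@]2(O)C(C)C | intermediate
27 | (E)-2-methylbut-2-enoyl chloride (tigloyl chloride) | C/C=C(\C)C(Cl)=O | starting material
28 | (1R,5S,6S,7S,10S)-1-O-tigloyl 5-O-[4-(pivaloyloxy)benzoyl] diester, 10-OH free | C/C=C(\C)C(=O)O[C@@H]1C=C(C)C[C@H](OC(=O)c3ccc(OC(=O)C(C)(C)C)cc3)[C@@H]2[C@]1(C)CC[C@]2(O)C(C)C | intermediate
29 | target CNP0273650.6, (1R,5S,6S,7S,10S)-1-O-tigloyl 5-O-(4-hydroxybenzoyl) diester, 10-OH free | C/C=C(\C)C(=O)O[C@@H]1C=C(C)C[C@H](OC(=O)c2ccc(O)cc2)[C@@H]2[C@]1(C)CC[C@]2(O)C(C)C | target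

## Step count and least certain steps

Total step count: 18. Longest linear sequence: 17 steps (steps 1 to 13 and 15 to 18 from 1; step 14 is a one-step branch from 22).

Step 11 (key step). Most likely to go wrong: insertion of propyne with the opposite orientation, so that the methyl-bearing carbon ends next to C1. Unhindered vinylcyclopropanes tend to put an alkyl group of a terminal alkyne away from the first bond formed, and the control here rests only on crowding at C1. Slow cycloaddition of this fully substituted cyclopropane, with alkyne oligomerisation and loss of the enol ether, is the second concern. Fallback: from 17, methyl propiolate is used in place of 18 under the same catalysis. An ester on the alkyne is directed electronically to the carbon that bonds to the vinyl terminus C4 and sterically away from C1, so the C3 methyl ester F1 should form. Reduction with i-Bu2AlH gives the allylic alcohol F2, mesylation gives the mesylate F3, and displacement of the primary allylic mesylate with LiBHEt3 turns the CH2 group into the C3 methyl group and returns to the route at 19.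

Step 6. Most likely to go wrong: exchange of the endo bromine instead of the exo one, which after the invertive hydride shift would put oxygen exo. Both positions are flanked by two carbon substituents and only chelation by the acetal distinguishes them. Decomposition of the carbenoid (α-elimination, C–H insertion) before the borane is captured is the second concern. Fallback: from 10, if exchange takes the endo bromine, the endo-lithio carbenoid F4 is trapped with chloro(isopropoxy)dimethylsilane. Lithium is replaced with retention, giving the endo-silyl exo-bromide F5. Treatment with t-BuLi and then methanol replaces the remaining bromine by hydrogen with retention (silane F6). Tamao oxidation (H2O2, KF, KHCO3) converts C–Si into C–OH with retention and returns to the route at 13.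

Step 5. Most likely to go wrong: poor facial selectivity of the carbene addition, since the two faces differ only by isopropyl against siloxy on C10, and thermal ring opening of the dibromide during isolation. Fallback: from 8, the triethylsilyl group is removed with Bu4NF to give the tertiary allylic alcohol F7. Dibromocarbene is added under phase-transfer conditions (CHBr3, 50% aq NaOH, BnEt3NCl), where a free allylic hydroxyl steers the carbene to its own face, giving the dibromo alcohol F8. Re-silylation with Et3SiOTf and 2,6-lutidine returns to the route at 10.

Step 12. Most likely to go wrong: protonation of C6 from the β face, or later equilibration, either of which gives the cis-fused ketone. Both faces of the enol ether are flanked by substituents of the two quaternary neighbours, and the cis-fused ketone is probably the more stable isomer. Fallback: from 19, protonation with a chiral Lewis-acid-assisted Brønsted acid (SnCl4 with one enantiomer of 1,1'-bi-2-naphthol, toluene, −78 °C), so that the face is chosen by the reagent and not by the substrate. This returns to the route at 20 and makes no new compound (F0).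

Step 13. Most likely to go wrong: enolisation and epimerisation at C6 before electron transfer, migration of the triethylsilyl group from the C10 oxygen to the new C5 alkoxide, or reductive loss of the allylic C1 oxygen. Incomplete thermodynamic control at C5 would give some 5β-alcohol. Fallback: from 20, reduction with LiBH(s-Bu)3, which should attack the open α face, gives the axial 5β-alcohol F9. A Mitsunobu esterification with 23 (PPh3, diisopropyl azodicarboxylate, toluene) then introduces the aroyl group with inversion at C5 and returns to the route at 25.

## Further compounds

F1 | step 11 | C3 methyl ester cycloadduct (CO2Me on C3 in place of the methyl group of 19) | CC(C)(C)[Si](C)(C)O[C@@H]1C=C(C(=O)OC)CC(O[Si](C)(C)C)=C2[C@]1(C)CC[C@]2(O[Si](CC)(CC)CC)C(C)C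
F2 | step 11 | allylic alcohol (CH2OH on C3) | CC(C)(C)[Si](C)(C)O[C@@H]1C=C(CO)CC(O[Si](C)(C)C)=C2[C@]1(C)CC[C@]2(O[Si](CC)(CC)CC)C(C)C
F3 | step 11 | allylic mesylate (CH2OSO2CH3 on C3) | CC(C)(C)[Si](C)(C)O[C@@H]1C=C(COS(C)(=O)=O)CC(O[Si](C)(C)C)=C2[C@]1(C)CC[C@]2(O[Si](CC)(CC)CC)C(C)C
F4 | step 6 | endo-lithio exo-bromo carbenoid (C1 epimer of 11) | CC(OCOCc1ccccc1)[C@]12[C@@](Br)([Li])[C@@]1(C)CC[C@]2(O[Si](CC)(CC)CC)C(C)C
F5 | step 6 | endo-(isopropoxydimethylsilyl) exo-bromide | CC(OCOCc1ccccc1)[C@]12[C@@](Br)([Si](C)(C)OC(C)C)[C@@]1(C)CC[C@]2(O[Si](CC)(CC)CC)C(C)C
F6 | step 6 | endo-(isopropoxydimethylsilyl)cyclopropane | CC(OCOCc1ccccc1)[C@]12[C@@H]([Si](C)(C)OC(C)C)[C@@]1(C)CC[C@]2(O[Si](CC)(CC)CC)C(C)C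
F7 | step 5 | tertiary allylic alcohol (8 without the triethylsilyl group) | CC(OCOCc1ccccc1)C1=C(C)CC[C@]1(O)C(C)C
F8 | step 5 | dibromo alcohol (10 without the triethylsilyl group) | CC(OCOCc1ccccc1)[C@]12C(Br)(Br)[C@@]1(C)CC[C@]2(O)C(C)C
F0 | step 12 | none | none
F9 | step 13 | 5β-alcohol (C5 epimer of 21) | CC(C)(C)[Si](C)(C)O[C@@H]1C=C(C)C[C@@H](O)[C@@H]2[C@]1(C)CC[C@]2(O[Si](CC)(CC)CC)C(C)C
A1 | alternative 1 | α-diazo ketone with 2,6-dimethoxy-4-methylphenyl on C10 | CC(=[N+]=[N-])C(=O)C[C@](O[Si](C)(C)C)(C(C)C)c1c(OC)cc(C)cc1OC
A2 | alternative 1 | bicyclic cycloheptatriene bis(methyl enol ether) with C8 ketone | COC1=CC(C)=CC(OC)=C2[C@]1(C)C(=O)C[C@]2(O[Si](C)(C)C)C(C)C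
A3 | alternative 2 | acylcyclopentene with tethered (E)-silyl enol ether | CC(C)(C)[Si](C)(C)O/C=C/[C@](C)(O)CC(=O)C1=C(C)CC[C@]1(O[Si](CC)(CC)CC)C(C)C
A4 | alternative 2 | tricyclic cyclobutane photoadduct | CC(C)(C)[Si](C)(C)O[C@@H]1[C@H]2[C@](C)(O)CC(=O)[C@@]23[C@]1(C)CC[C@]3(O[Si](CC)(CC)CC)C(C)C
A5 | alternative 3 | epoxy cyclodecadiene (C1–C7 epoxide, C2=C3 with cis ring bonds, C6=C10 with trans ring bonds) | CC(C)(C)[Si](C)(C)O[C@H]1C/C(C)=C\[C@H]2O[C@@]2(C)CC/C(C(C)C)=C/1
A6 | alternative 3 | bicyclic 1,10-diol with C5 silyl ether | O[C@@H]1C=C(C)C[C@H](O[Si](C)(C)C(C)(C)C)[C@@H]2[C@]1(C)CC[C@]2(O)C(C)C
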